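**Retrosynthetic overview**
- The aryl ether (C1–OAr) is made last by a Mitsunobu reaction of a (2S,3R,5R)-oxolane diol with isofraxidin; the C5 isobutenyl group comes from a C5 formyl group by Wittig olefination.
- The C3 carbinol (CH3, OH) comes from an exocyclic C3=CH2 by Markovnikov radical hydration, with oxygen entering anti to the C2 arm.
- Enabling feature: in the oxolane ring O1–C2–C3–C4–C5, the methyl/hydroxyl carbon C3 is a latent alkenyl carbon bonded to C2, whose own oxygen is the ring O1, and C5 is an O-bearing sp3 carbon two atoms away. The ring is therefore the formal [3+2] adduct of a 2-metalloallyl unit (C3 nucleophile, C5 electrophile) and an aldehyde C2=O1.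
- Key disconnection: C2–C3 (Nozaki–Hiyama–Kishi alkenylation) and O1–C5 (Williamson closure) in one flask, from a 2-iodoallyl mesylate (C5 bought, from (S)-benzyl glycidyl ether) and silyloxyacetaldehyde.
- Ring order: the oxolane is the only ring made (step 4); the coumarin is bought as isofraxidin and attached in step 10.

Key step: step 4

Remark: oxolane locants are used for all ring intermediates (O1; C2 carries the CH2O arm; C3 the methyl/hydroxyl carbon; C5 the isobutenyl carbon or its precursor). The antipode of the chromium ligand in step 4 has to be matched to the R carbinol; both antipodes are accessible.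

Step 1
Reactants: 1 (S)-benzyl glycidyl ether
Product: 2 (2S)-1-(benzyloxy)pent-4-yn-2-ol
Conditions: LiC≡CH·H2NCH2CH2NH2, DMSO, 0 °C to rt; then H2O
Reagents that add atoms: lithium acetylide–ethylenediamine complex, [Li]C#C.NCCN
Why: Epoxide alkynylation: the acetylide opens the terminal epoxide by SN2 attack at its CH2 carbon, so the bought stereocenter is not touched.

Step 2
Reactants: 2 (2S)-1-(benzyloxy)pent-4-yn-2-ol
Product: 3 (2S)-1-(benzyloxy)pent-4-yn-2-yl methanesulfonate
Conditions: MsCl, Et3N, CH2Cl2, 0 °C
Reagents that add atoms: methanesulfonyl chloride, CS(=O)(=O)Cl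
Why: Mesylation of the secondary alcohol with retention turns the future C5 into an SN2 electrophile.

Step 3
Reactants: 3 (2S)-1-(benzyloxy)pent-4-yn-2-yl methanesulfonate
Product: 5 (2S)-1-(benzyloxy)-4-iodopent-4-en-2-yl methanesulfonate, via iodoalkenylborane 4 (not isolated)
Conditions: B-I-9-BBN, pentane/CH2Cl2, −20 to 0 °C; then AcOH, 0 °C
Reagents that add atoms: B-iodo-9-borabicyclo[3.3.1]nonane, IB1C2CCCC1CCC2
Why: Haloboration–protonolysis (Markovnikov hydroiodination): syn addition of B–I puts boron on the terminal and iodine on the internal alkyne carbon, and acetic acid then replaces boron by hydrogen; the benzyl ether and the mesylate should survive at low temperature.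

Step 4
Reactants: 5 (2S)-1-(benzyloxy)-4-iodopent-4-en-2-yl methanesulfonate, 6 (tert-butyldimethylsilyloxy)acetaldehyde
Product: 8 tert-butyl{[(2R,5R)-5-[(benzyloxy)methyl]-3-methylideneoxolan-2-yl]methoxy}dimethylsilane, via hydroxy mesylate 7 (not isolated)
Conditions: CrCl2 (10 mol %), chiral oxazoline–sulfonamide ligand (12 mol %), proton sponge, NiCl2·2,9-dimethyl-1,10-phenanthroline (2 mol %), Mn, Cp2ZrCl2, LiCl, MeCN, rt; then MeOH, K2CO3, 45 °C, same flask
Reagents that add atoms: none
Why: Ni(0) inserts into the C–I bond of 5 and hands the alkenyl group to Cr(III); the alkenylchromium bound to the chiral ligand adds to the aldehyde carbon of 6 (C2–C3 bond), Cp2ZrCl2 takes over the alkoxide and Mn returns Cr(III) to Cr(II) (catalytic asymmetric Nozaki–Hiyama–Kishi reaction). Methanol then frees alcohol 7, whose C2 oxygen displaces the C5 mesylate (O1–C5 bond, Williamson etherification), closing the oxolane by a 5-exo-tet attack. The closest known reaction type is the Ni/Cr coupling followed by SN2 cyclisation that is used for 3-methylene-2,5-disubstituted oxolanes. C2 is set by the chiral chromium complex (reagent control, since the remote mesylate centre gives little bias), and C5 comes from the (S)-mesylate by inversion, which should give the 2,5-trans ring. The step needs chemoselectivity of the organometallic for the aldehyde over the mesylate and silyl ether, and substitution over elimination or silyl migration in the closure. The low basicity of alkenylchromium, the non-allylic secondary mesylate, the mild carbonate base and the favoured five-membered closure should secure this; any C2 epimer would appear as the separable 2,5-cis oxolane.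

Step 5
Reactants: 8 tert-butyl{[(2R,5R)-5-[(benzyloxy)methyl]-3-methylideneoxolan-2-yl]methoxy}dimethylsilane
Product: 9 (2S,3R,5R)-5-[(benzyloxy)methyl]-2-({[tert-butyl(dimethyl)silyl]oxy}methyl)-3-methyloxolan-3-ol
Conditions: Co(acac)2 (20 mol %), PhSiH3, O2 (1 atm), THF, rt
Reagents that add atoms: dioxygen, O=O
Why: Mukaiyama hydration: hydrogen atom transfer to the CH2 terminus gives the tertiary C3 radical, which should be trapped by O2 on the face anti to the adjacent C2 silyloxymethyl arm, so the hydroxyl ends trans to that arm and cis to the C5 arm (3R) and the former methylene becomes the methyl group.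

Step 6
Reactants: 9 (2S,3R,5R)-5-[(benzyloxy)methyl]-2-({[tert-butyl(dimethyl)silyl]oxy}methyl)-3-methyloxolan-3-ol
Product: 10 (2S,3R,5R)-2-({[tert-butyl(dimethyl)silyl]oxy}methyl)-5-(hydroxymethyl)-3-methyloxolan-3-ol
Conditions: H2 (1 atm), Pd/C, EtOAc, rt
Reagents that add atoms: none
Why: Hydrogenolysis of the benzyl ether; no alkene is present at this stage and the silyl ether and tertiary alcohol are inert.

Step 7
Reactants: 10 (2S,3R,5R)-2-({[tert-butyl(dimethyl)silyl]oxy}methyl)-5-(hydroxymethyl)-3-methyloxolan-3-ol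
Product: 11 (2R,4R,5S)-5-({[tert-butyl(dimethyl)silyl]oxy}methyl)-4-hydroxy-4-methyloxolane-2-carbaldehyde
Conditions: Dess–Martin periodinane, NaHCO3, CH2Cl2, 0 °C to rt
Reagents that add atoms: none
Why: Dess–Martin oxidation takes the primary alcohol to the aldehyde under buffered, non-epimerising conditions; the tertiary alcohol cannot be oxidised.

Step 8
Reactants: 11 (2R,4R,5S)-5-({[tert-butyl(dimethyl)silyl]oxy}methyl)-4-hydroxy-4-methyloxolane-2-carbaldehyde
Product: 12 (2S,3R,5R)-2-({[tert-butyl(dimethyl)silyl]oxy}methyl)-3-methyl-5-(2-methylprop-1-en-1-yl)oxolan-3-ol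
Conditions: i-PrPPh3I (excess), n-BuLi, THF, 0 °C; then 11, −78 to 0 °C
Reagents that add atoms: isopropyltriphenylphosphonium iodide, CC(C)[P+](c1ccccc1)(c1ccccc1)c1ccccc1.[I-]
Why: Wittig olefination with the non-stabilised isopropylidene ylide gives the trisubstituted alkene without an E/Z question; excess ylide covers the free hydroxyl and the low temperature should protect the α-oxy stereocenter.

Step 9
Reactants: 12 (2S,3R,5R)-2-({[tert-butyl(dimethyl)silyl]oxy}methyl)-3-methyl-5-(2-methylprop-1-en-1-yl)oxolan-3-ol
Product: 13 (2S,3R,5R)-2-(hydroxymethyl)-3-methyl-5-(2-methylprop-1-en-1-yl)oxolan-3-ol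
Conditions: TBAF, THF, 0 °C to rt
Reagents that add atoms: none
Why: Fluoride desilylation frees the primary alcohol under non-acidic conditions that leave the acid-sensitive allylic ether at C5 intact.

Step 10
Reactants: 13 (2S,3R,5R)-2-(hydroxymethyl)-3-methyl-5-(2-methylprop-1-en-1-yl)oxolan-3-ol, 14 isofraxidin (7-hydroxy-6,8-dimethoxy-2H-chromen-2-one)
Product: 15 7-{[(2S,3R,5R)-3-hydroxy-3-methyl-5-(2-methylprop-1-en-1-yl)oxolan-2-yl]methoxy}-6,8-dimethoxy-2H-chromen-2-one
Conditions: PPh3, DIAD, THF, 0 °C to rt
Reagents that add atoms: none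
Why: Mitsunobu etherification: the acidic 7-hydroxyl of isofraxidin displaces the activated primary alcohol at a CH2 carbon, so no stereocenter is touched and the tertiary alcohol is not activated.

**Compound list**
1 | (S)-benzyl glycidyl ether, (2S)-2-[(benzyloxy)methyl]oxirane | c1ccccc1COC[C@@H]1CO1 | starting material
2 | (2S)-1-(benzyloxy)pent-4-yn-2-ol | C#CC[C@H](O)COCc1ccccc1 | intermediate
3 | (2S)-1-(benzyloxy)pent-4-yn-2-yl methanesulfonate | C#CC[C@H](OS(C)(=O)=O)COCc1ccccc1 | intermediate
4 | 9-[(1Z,4S)-5-(benzyloxy)-2-iodo-4-(methanesulfonyloxy)pent-1-en-1-yl]-9-borabicyclo[3.3.1]nonane | I\C(C[C@H](OS(C)(=O)=O)COCc1ccccc1)=C/B1C2CCCC1CCC2 | intermediate (not isolated)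
5 | (2S)-1-(benzyloxy)-4-iodopent-4-en-2-yl methanesulfonate | C=C(I)C[C@H](OS(C)(=O)=O)COCc1ccccc1 | intermediate
6 | (tert-butyldimethylsilyloxy)acetaldehyde | CC(C)(C)[Si](C)(C)OCC=O | starting material
7 | (2S,5R)-1-(benzyloxy)-6-{[tert-butyl(dimethyl)silyl]oxy}-5-hydroxy-4-methylidenehexan-2-yl methanesulfonate (formed as its zirconium alkoxide, freed by methanol) | CC(C)(C)[Si](C)(C)OC[C@H](O)C(=C)C[C@H](OS(C)(=O)=O)COCc1ccccc1 | intermediate (not isolated)
8 | tert-butyl{[(2R,5R)-5-[(benzyloxy)methyl]-3-methylideneoxolan-2-yl]methoxy}dimethylsilane | CC(C)(C)[Si](C)(C)OC[C@@H]1O[C@@H](COCc2ccccc2)CC1=C | intermediate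
9 | (2S,3R,5R)-5-[(benzyloxy)methyl]-2-({[tert-butyl(dimethyl)silyl]oxy}methyl)-3-methyloxolan-3-ol | CC(C)(C)[Si](C)(C)OC[C@@H]1O[C@@H](COCc2ccccc2)C[C@@]1(C)O | intermediate
10 | (2S,3R,5R)-2-({[tert-butyl(dimethyl)silyl]oxy}methyl)-5-(hydroxymethyl)-3-methyloxolan-3-ol | CC(C)(C)[Si](C)(C)OC[C@@H]1O[C@@H](CO)C[C@@]1(C)O | intermediate
11 | (2R,4R,5S)-5-({[tert-butyl(dimethyl)silyl]oxy}methyl)-4-hydroxy-4-methyloxolane-2-carbaldehyde | CC(C)(C)[Si](C)(C)OC[C@@H]1O[C@@H](C=O)C[C@@]1(C)O | intermediate
12 | (2S,3R,5R)-2-({[tert-butyl(dimethyl)silyl]oxy}methyl)-3-methyl-5-(2-methylprop-1-en-1-yl)oxolan-3-ol | CC(C)(C)[Si](C)(C)OC[C@@H]1O[C@@H](C=C(C)C)C[C@@]1(C)O | intermediate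
13 | (2S,3R,5R)-2-(hydroxymethyl)-3-methyl-5-(2-methylprop-1-en-1-yl)oxolan-3-ol | OC[C@@H]1O[C@@H](C=C(C)C)C[C@@]1(C)O | intermediate
14 | isofraxidin, 7-hydroxy-6,8-dimethoxy-2H-chromen-2-one | COc1cc2ccc(=O)oc2c(OC)c1O | starting material
15 | 7-{[(2S,3R,5R)-3-hydroxy-3-methyl-5-(2-methylprop-1-en-1-yl)oxolan-2-yl]methoxy}-6,8-dimethoxy-2H-chromen-2-one | COc1cc2ccc(=O)oc2c(OC)c1OC[C@@H]1O[C@@H](C=C(C)C)C[C@@]1(C)O | target

**Step count**
Total steps: 10. Longest linear sequence: 10 steps (1 to 15); 6 and 14 are bought and enter in steps 4 and 10.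

**Steps most likely to fail**

Step 4. The risk is incomplete reagent control in the C–C bond formation, that is, erosion of facial selectivity at the aldehyde, or slow catalyst turnover. The fallback sets out from 5 and 6 and separates bond formation from stereocontrol. A stoichiometric achiral CrCl2/NiCl2 coupling (DMSO/THF, rt) would give 7 together with its carbinol epimer (2S,5S)-1-(benzyloxy)-6-{[tert-butyl(dimethyl)silyl]oxy}-5-hydroxy-4-methylidenehexan-2-yl methanesulfonate F1. Dess–Martin oxidation of the mixture would give the single enone (2S)-1-(benzyloxy)-6-{[tert-butyl(dimethyl)silyl]oxy}-4-methylidene-5-oxohexan-2-yl methanesulfonate F2. A CBS reduction (catecholborane, toluene, −78 °C) would then return 7 alone, using the oxazaborolidine antipode that gives the 5R carbinol, expected to be the R catalyst if the alkenyl arm acts as the large group. K2CO3 in MeOH would close 7 to 8, where the fallback rejoins the route.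

Step 5. The risk is poor facial discrimination in the capture of the C3 radical, together with competing reduction of the alkene to the alkane. The fallback sets out from 8 and uses an ionic two-step hydration. Epoxidation with m-CPBA (NaHCO3, CH2Cl2, 0 °C), with attack anti to the C2 arm, should give the spiro-epoxide (3S,4S,6R)-6-[(benzyloxy)methyl]-4-({[tert-butyl(dimethyl)silyl]oxy}methyl)-1,5-dioxaspiro[2.4]heptane F3, whose diastereomers can be separated before the next step. Opening with LiEt3BH (THF, 0 °C) at the CH2 carbon would give 9, where the fallback rejoins the route.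

Step 8. The risk is slow olefination by the hindered ylide, which would leave time for base-induced epimerisation at the α-oxy carbon and for masking of the formyl group as a hemiacetal by the cis C3 hydroxyl. The fallback sets out from 11. Methylenation with Ph3P=CH2 (THF, −78 to 0 °C), which is fast, should give (2S,3R,5R)-2-({[tert-butyl(dimethyl)silyl]oxy}methyl)-5-ethenyl-3-methyloxolan-3-ol F4. Cross-metathesis with 2-methyl-2-butene (second-generation ruthenium alkylidene catalyst, 40 °C) would install the isobutenyl group and return to the route at 12.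

**Further compounds**
F1 | step 4 | (2S,5S)-1-(benzyloxy)-6-{[tert-butyl(dimethyl)silyl]oxy}-5-hydroxy-4-methylidenehexan-2-yl methanesulfonate | CC(C)(C)[Si](C)(C)OC[C@@H](O)C(=C)C[C@H](OS(C)(=O)=O)COCc1ccccc1
F2 | step 4 | (2S)-1-(benzyloxy)-6-{[tert-butyl(dimethyl)silyl]oxy}-4-methylidene-5-oxohexan-2-yl methanesulfonate | CC(C)(C)[Si](C)(C)OCC(=O)C(=C)C[C@H](OS(C)(=O)=O)COCc1ccccc1
F3 | step 5 | (3S,4S,6R)-6-[(benzyloxy)methyl]-4-({[tert-butyl(dimethyl)silyl]oxy}methyl)-1,5-dioxaspiro[2.4]heptane | CC(C)(C)[Si](C)(C)OC[C@@H]1O[C@@H](COCc2ccccc2)C[C@]13CO3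
F4 | step 8 | (2S,3R,5R)-2-({[tert-butyl(dimethyl)silyl]oxy}methyl)-5-ethenyl-3-methyloxolan-3-ol | CC(C)(C)[Si](C)(C)OC[C@@H]1O[C@@H](C=C)C[C@@]1(C)O
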